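(The data were computed with made-up constants, and the scatter is random.)

Hold beta against Thursday's run before spending any material: both take 26 mM of first nucleophile and 16 mM of second nucleophile at 40 °C, and they differ in protic impurity, 10.0 mM in beta against 15 mM on Thursday.

| flask | starting material | first nucleophile | second nucleophile | protic impurity | temperature | remark | time |
|---|---|---|---|---|---|---|---|
| Saturday's | 20 mM | 26 mM | 16 mM | 10 mM | 25 °C | run made earlier |  |
| Tuesday's | 20 mM | 36 mM | 16 mM | 10 mM | 40 °C | run made earlier |  |
| Wednesday's | 20 mM | 57 mM | 16 mM | 10 mM | 25 °C | run made earlier |  |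
| Thursday's | 20 mM | 26 mM | 16 mM | 15 mM | 40 °C | run made earlier |  |
| beta | 20 mM | 26.0 mM | 16.0 mM | 10.0 mM | 40 °C | everything together at the start | 3.0 min |
| alpha | 20 mM | 26.0 mM | 16.0 mM (fed, over 2.5 min) | 10.0 mM |  | the addition at 20 °C, then warmed to 40 °C; the feed brings no volume worth counting | 3.0 min |
| delta | 20 mM | 26.0 mM | 16.0 mM | 10.0 mM |  | everything together at the start at 20 °C, warmed to 40 °C at 2.5 min | 3.0 min |
| zeta | 20 mM | 26.0 mM | 16.0 mM (fed, over 2.5 min) | 10.0 mM | 40 °C | all else is in the flask from the start; the feed brings no volume worth counting | 3.0 min |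

Saturday's run (percent of the starting material charged)

| time / min | other capture product / % | target / % | starting material / % |
|---|---|---|---|
| 0.333 | 1.3 | 3.2 | 91.1 |
| 1.00 | 4.0 | 12.1 | 76.1 |
| 2.00 | 6.5 | 19.0 | 57.8 |
| 3.00 | 8.7 | 25.0 | 46.5 |
| 4.00 | 12.2 | 28.2 | 36.1 |
| 5.00 | 14.7 | 30.8 | 28.8 |
| 6.00 | 16.6 | 34.3 | 22.9 |

Tuesday's run (percent of the starting material charged)

| time / s | other capture product / % | target / % | starting material / % |
|---|---|---|---|
| 15.0 | 4.5 | 16.0 | 75.2 |
| 30.0 | 7.7 | 26.9 | 57.1 |
| 50.0 | 11.9 | 35.8 | 38.8 |
| 60.0 | 13.7 | 39.7 | 32.7 |
| 80.0 | 18.9 | 43.7 | 23.0 |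
| 90.0 | 20.1 | 45.1 | 18.5 |
| 120 | 24.6 | 47.6 | 11.4 |

Wednesday's run (percent of the starting material charged)

| time / min | other capture product / % | target / % | starting material / % |
|---|---|---|---|
| 0.500 | 0.8 | 6.4 | 86.3 |
| 1.00 | 1.4 | 12.8 | 75.5 |
| 2.00 | 4.1 | 22.8 | 59.2 |
| 3.00 | 3.9 | 28.9 | 46.1 |
| 4.00 | 5.4 | 34.8 | 35.8 |

Thursday's run (percent of the starting material charged)

| time / s | other capture product / % | target / % | starting material / % |
|---|---|---|---|
| 20.0 | 6.4 | 18.2 | 65.7 |
| 40.0 | 12.4 | 29.2 | 44.0 |
| 60.0 | 16.9 | 34.8 | 30.2 |
| 80.0 | 21.7 | 37.4 | 19.4 |
| 120 | 28.8 | 39.9 | 9.5 |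

(scatter of a reading: 0.5 percentage points)

- which flask leads in amount of other capture product, in percent of the starting material charged ("all alike" within 1.5 percentage points) (beta / alpha / delta / zeta / all alike)
- how much other capture product is there at the end, in percent of the starting material charged: beta
- how much other capture product is there at the end, in percent of the starting material charged: alpha
- how much other capture product is there at the end, in percent of the starting material charged: delta
- how much other capture product is there at the end, in percent of the starting material charged: zeta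

- the numbers in the tables scatter with a standard deviation of 0.5 percentage points

Tuesday's run has beta's impurity and temperature. Treated as first order, its last reading gives the starting material a rate constant of 1.09 min⁻¹, so I expect 3.85 % left in beta at 3.0 min. At that last reading, Tuesday's run has 81.5 % of its consumed starting material in target plus other capture product; I call this fraction the capture share. The first nucleophile hardly moves it: at 25 °C and 3.00 min, Saturday's run with 26 mM gives 63.0 % and Wednesday's with 57 mM gives 60.9 %. Impurity does move it, since Thursday's run gives 75.9 %, less than Tuesday's.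

That is the early end of the reckoning, and Thursday's last readings give the late end. Between 80.0 s and 120 s the other capture product gains 7.1 points, more than the target's 2.5 points, so the target is stalling. Scaling Thursday's 39.9 % by the two shares puts beta's target ceiling at 42.8 %. Beta captures 78.4 %, and the difference, 35.5 %, is my other capture product. Saturday's 46.5 % of starting material at 3.00 min, more than Tuesday's 11.4 % at 120 s, tells me that alpha and delta, held cold, convert less than beta. That comparison cannot place zeta, which runs at 40 °C like beta, so I expect the same conversion there, and I look at the split instead. At 4.00 min, target over other capture product reads 6.44 in Wednesday's run with 57 mM of first nucleophile, higher than the 2.31 in Saturday's run with 26 mM, so the split follows the ratio of the two nucleophiles. Zeta's second nucleophile comes in over 2.5 min, which keeps that ratio high while its starting material is being consumed, so I expect less other capture product in zeta than in beta, and I put beta first.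

The forecast also names beta, citing “late flux going to other product”, with 34 % for beta, a little below my figure, 11 % for alpha, 13.5 % for delta and 21 % for zeta.

The flasks give 36.5 % in beta, 10.9 % in alpha, 12.5 % in delta and 24.4 % in zeta, so beta leads.

    first nucleophile → decomposed reagent (k = 0.0200 s⁻¹, Ea = 82.0 kJ mol⁻¹)
    starting material → intermediate (k = 0.0150 s⁻¹, Ea = 87.0 kJ mol⁻¹)
    first nucleophile + intermediate → target (k = 1900 L mol⁻¹ s⁻¹, Ea = 37.0 kJ mol⁻¹)
    second nucleophile + intermediate → other capture product (k = 810 L mol⁻¹ s⁻¹, Ea = 42.0 kJ mol⁻¹)
    starting material + protic impurity → quenched substrate (k = 0.410 L mol⁻¹ s⁻¹, Ea = 37.0 kJ mol⁻¹)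
    (constants at 40 °C)

In beta at 3.00 min, target 42.2 % and other capture product 36.5 % make a capture share of 81.8 %, with the first nucleophile, the limiting reagent, at 0.656 % of its charge. Now read the same flask at 2.0 min. My rate constant leaves 11.4 % starting material, the capture share gives 72.2 % captured, and subtracting the ceiling leaves 29.4 % other capture product. That flask holds 11.3 % starting material, 41.5 % target and 30.8 % other capture product.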